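Compound numbers 1–20 are fixed by the steps below and used throughout. The chain carbons are numbered C1 (on ring B, the dihydroxy arene) to C14 (on ring A, the monohydroxy arene).

## Analysis of the target

Compound 20 is a 20-membered macrocycle: fourteen methylene carbons and a diaryl ether oxygen bridge the two benzene rings, and the ring path takes three atoms of ring A and two of ring B. Ring A is 1,3,5-trisubstituted (OH, O-aryl and C14, all meta). Ring B is tetrasubstituted: its ether carbon lies between a hydroxyl-bearing carbon and the carbon that carries C1, and the second hydroxyl is para to the ether carbon. There is no stereocentre and, at this ring size, no lasting planar chirality, so the geometry of any alkene met on the way is of no consequence. The three phenols make both rings electron-rich and sensitive to oxidation under base; they are best carried as methyl ethers, which tolerate hydride, strong base and peracid, while the diaryl ether itself is inert. The two difficulties are the di-ortho-substituted ether carbon of ring B and the closure of a large ring whose chain carries no functional group. The strategy rests on the benzylic bond C13–C14 at ring A: this CH2–CH2 unit can be read as what remains of a CH2–SO2–CH2 unit in a ring one atom larger, so the macrocycle can be closed at sulfur and the sulfur then deleted.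

## Retrosynthetic reasoning

**20 ⇒ 19.** The three O–H bonds are traced back to O–CH3 bonds. Methyl ethers are the smallest protecting groups that survive every later condition, and aryl methyl ethers are cleaved by a boron Lewis acid without touching the diaryl ether.

**19 ⇒ 18.** A C13=C14 double bond is introduced retrosynthetically. Its hydrogenation is trivial, and it is the natural product of a sulfone contraction.

**18 ⇒ 15 (key disconnection).** The C13–C14 bond is cut and a sulfonyl group is inserted between the two carbons, giving the 21-membered benzyl alkyl sulfone 15. The cut is made at the ring A benzylic bond and not at the ring B end for three reasons: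
- C14 then becomes a benzylic carbon flanked by the sulfonyl group and ring A, so its protons are acidic enough for halogenation in the flask.
- The ring A benzylic carbon can come from a benzoate ester in a commercial arene, and it has only meta neighbours.
- The ring B benzylic carbon is needed as a formyl group, both to activate the ether formation and to carry the chain.

What is gained is that the carbon–carbon bond is formed in a unimolecular contraction (through 16 and 17), and the ring closure proper is moved to sulfur.

**15 ⇒ 13.** The two S=O bonds are removed, leaving the cyclic sulfide 13; the forward step is a peracid oxidation in which sulfur outruns the arenes.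

**13 ⇒ 11.** Both C–S bonds are cut, giving the open dibromide 11 and an inorganic sulfide. A soft sulfur nucleophile and two primary halides give the most forgiving kind of large-ring closure; the forward reaction passes through the thiolate 12.

**11 ⇒ 10 ⇒ 9.** The two C–Br bonds go back to the C–OH bonds of diol 10, and the benzylic alcohol goes back to the methyl ester of 9. The ester is the form in which ring A is bought.

**9 ⇒ 8 ⇒ 4 + 6.** The C1–C2 bond is cut as an alkene (8). Olefination of aldehyde 4 with the ylide 7 from the C12 phosphonium salt 6, itself from bromo alcohol 5, delivers all thirteen carbons of the ring B side of the chain with the terminal oxygen in place.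

**4 ⇒ 2 + 3.** The diaryl ether C–O bond at ring B is cut. The formyl group ortho to the bromine of 2 is what makes this crowded coupling with phenol 3 feasible, and it is the same carbon that becomes C1.

**2 ⇒ 1.** The C–Br bond is removed; bromination of 1 is directed to the position ortho to the formyl group by the two methoxy groups.

## Alternatives that were turned down

**Alternative 1:** Ring B is taken apart at the two bonds flanking the hydroxyl carbon next to the ether carbon; that carbon is supplied by CO.
- Forward key step: the macrocyclic 3-acetoxy-1,4-enyne A2 (ring A bound through an enol ether oxygen to the alkene terminus, the chain on the internal alkene carbon) is treated with [Rh(CO)2Cl]2 under CO. A 1,2-acetoxy shift, CO insertion to a dienyl ketene and a six-electron electrocyclisation then give A1.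
- For it: ring B is built with all four substituents placed by connectivity, its two oxygens come out differentiated (free OH and acetate), and the hindered diaryl ether is never made by cross-coupling. On these points it is stronger than the chosen route.
- Against it: the key step closes only ring B, so A2 still needs a macrocyclisation of its own. A2 combines an acid-labile aryl enol ether of defined geometry with a propargylic acetate and is much longer to prepare than 15. The benzannulation would also have to tolerate an aryloxy group on the alkene carbon that bonds to the CO carbon, where the electron-rich terminus could divert the rhodium carbene.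
- Comparison: the chosen strategy offers two purchased arenes and a ring closure and contraction that both have close precedent.

**Alternative 2:** The C1–C2 bond at ring B is cut.
- Forward key step: the 2-aryl-1,3-dithiane A4, with a 13-carbon ω-bromoalkyl chain on ring A, is deprotonated with LiN(i-Pr)2 and alkylated intramolecularly to the macrocyclic dithiane A3. Raney Ni and ether cleavage follow.
- For it: the formyl group serves twice, first as activator for the ether and then as acyl anion equivalent. A carbon–carbon bond closes the ring directly, and only two steps follow the closure against four after the sulfide closure here. On step count after ring closure it is the stronger plan.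
- Against it: a strongly basic organolithium must be held at high dilution long enough for a 20-membered closure. The carbanion sits next to an ortho aryloxy group on an electron-rich ring, so it is hindered and poorly stabilised, and elimination at the bromide, proton transfer and oligomerisation compete. The long chain must also be built on ring A while the ring B formyl group is masked.
- Comparison: the chosen strategy closes the ring with sulfide in a protic medium and forms the carbon–carbon bond without any dilution requirement.

**Alternative 3:** Ring A is cut at two bonds (chain-bearing carbon to the adjacent CH, and aryloxy carbon to the neighbouring carbon) and assembled from a 2-pyrone and an aryl ethynyl ether.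
- Forward key step: A6 is heated at high dilution. Cycloaddition of the ester-activated pyrone across C3 and C6 with the ethynyl ether, followed by loss of CO2, gives A5.
- For it: one step makes ring A, fixes its all-meta pattern by the polarity of the two partners, and closes the macrocycle. In bonds formed per step it is stronger than the chosen route.
- Against it: a fourteen-methylene tether gives the intramolecular reaction no entropic advantage, so high temperature and high dilution are needed together. Aryl ethynyl ethers hydrate and rearrange under such heating. Both fragments need several steps, and the ester of A5 is foreign to the target and costs a hydrolysis and a decarboxylation.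
- Comparison: the chosen strategy offers commercial rings with the correct substitution and no group to remove afterwards except the methyl ethers.

Key step: step 10

Assumption: racemic intermediates (14, 16, 17) and alkenes that may form as E/Z mixtures (8, 18) are drawn as one form, since all forms converge on the same later compound.

## Route

Step 1
Reactants: 1 3,5-dimethoxybenzaldehyde
Product: 2 2-bromo-3,5-dimethoxybenzaldehyde
Conditions: NBS (1.0 equiv), MeCN, 0 °C → rt
Reagents that add atoms: N-bromosuccinimide, O=C1CCC(=O)N1Br
Why: Electrophilic aromatic bromination; C2 is ortho to one methoxy group and para to the other and is less hindered than C4 between the two methoxy groups, and one equivalent of NBS should stop at the monobromide.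

Step 2
Reactants: 2 2-bromo-3,5-dimethoxybenzaldehyde; 3 methyl 3-hydroxy-5-methoxybenzoate
Product: 4 methyl 3-(2-formyl-4,6-dimethoxyphenoxy)-5-methoxybenzoate
Conditions: CuI (cat.), N,N-dimethylglycine·HCl, Cs2CO3, dioxane, 100 °C
Reagents that add atoms: none
Why: Ullmann-type diaryl ether synthesis; the ortho formyl group lowers the electron density at the C–Br carbon and can coordinate copper, which should offset the two ortho substituents, while the phenoxide of 3 is unhindered and dry carbonate leaves the ester and the non-enolisable aldehyde intact.

Step 3
Reactants: 5 12-bromododecan-1-ol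
Product: 6 (12-hydroxydodecyl)triphenylphosphonium bromide
Conditions: PPh3, MeCN, reflux
Reagents that add atoms: triphenylphosphine, c1ccc(cc1)P(c1ccccc1)c1ccccc1
Why: SN2 quaternisation of the phosphine by a primary bromide; the free hydroxyl does not interfere.

Step 4
Reactants: 4 methyl 3-(2-formyl-4,6-dimethoxyphenoxy)-5-methoxybenzoate; 6 (12-hydroxydodecyl)triphenylphosphonium bromide
Product: 8 methyl 3-[2-[(1Z)-13-hydroxytridec-1-en-1-yl]-4,6-dimethoxyphenoxy]-5-methoxybenzoate, via ylide alkoxide 7 (not isolated)
Conditions: 6, NaN(SiMe3)2 (2.1 equiv), THF, −78 → 0 °C; then 4, −78 → 0 °C; H2O quench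
Reagents that add atoms: none
Why: Wittig olefination with a non-stabilised ylide; two equivalents of base give 7, which should add to the aldehyde far faster than to the aryl ester at low temperature, and the mainly Z geometry expected is erased in step 5. Any ester exchange caused by the alkoxide would be repaired in step 6, where every benzoate ester is reduced to the same diol.

Step 5
Reactants: 8 methyl 3-[2-[(1Z)-13-hydroxytridec-1-en-1-yl]-4,6-dimethoxyphenoxy]-5-methoxybenzoate
Product: 9 methyl 3-[2-(13-hydroxytridecyl)-4,6-dimethoxyphenoxy]-5-methoxybenzoate
Conditions: H2 (1 atm), Pd/C, EtOAc, rt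
Reagents that add atoms: none
Why: Catalytic hydrogenation of a disubstituted styrene-type alkene; aryl ethers, the ester and the primary alcohol are inert under these conditions.

Step 6
Reactants: 9 methyl 3-[2-(13-hydroxytridecyl)-4,6-dimethoxyphenoxy]-5-methoxybenzoate
Product: 10 13-[2-[3-(hydroxymethyl)-5-methoxyphenoxy]-3,5-dimethoxyphenyl]tridecan-1-ol
Conditions: LiAlH4, THF, 0 °C → rt; Rochelle salt work-up
Reagents that add atoms: none
Why: Hydride reduction of a benzoate ester to the benzylic alcohol; nothing else in 9 is reducible.

Step 7
Reactants: 10 13-[2-[3-(hydroxymethyl)-5-methoxyphenoxy]-3,5-dimethoxyphenyl]tridecan-1-ol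
Product: 11 1-(13-bromotridecyl)-2-[3-(bromomethyl)-5-methoxyphenoxy]-3,5-dimethoxybenzene
Conditions: CBr4, PPh3, CH2Cl2, 0 °C → rt
Reagents that add atoms: carbon tetrabromide, BrC(Br)(Br)Br
Why: Appel reaction; both primary alcohols are converted by SN2 through alkoxyphosphonium ions, and the benzylic bromide, having only meta oxygen substituents, is not prone to ionisation.

Step 8
Reactants: 11 1-(13-bromotridecyl)-2-[3-(bromomethyl)-5-methoxyphenoxy]-3,5-dimethoxybenzene
Product: 13 21-membered cyclic benzyl alkyl sulfide (ring A–CH2–S–(CH2)13–ring B; tri-O-methyl), via bromo thiolate 12 (not isolated)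
Conditions: Na2S·9H2O, EtOH/THF/H2O, slow simultaneous addition (final ca. 2 mM), reflux
Reagents that add atoms: sodium sulfide (used as the nonahydrate), [Na+].[Na+].[S-2]
Why: Double SN2 displacement by sulfide; the benzylic bromide reacts first to give thiolate 12, whose soft sulfur then closes the 21-membered ring on the primary bromide (exo-tet), and slow addition keeps the concentration low enough to disfavour oligomers.

Step 9
Reactants: 13 21-membered cyclic benzyl alkyl sulfide
Product: 15 21-membered cyclic benzyl alkyl sulfone (tri-O-methyl), via sulfoxide 14 (not isolated)
Conditions: mCPBA (2.3 equiv), NaHCO3, CH2Cl2, 0 °C → rt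
Reagents that add atoms: 3-chloroperbenzoic acid, OOC(=O)c1cccc(Cl)c1
Why: Peracid oxidation of a dialkyl sulfide through the sulfoxide to the sulfone; sulfur is oxidised much faster than the methoxy arenes, and bicarbonate buffers the acid formed.

Step 10
Reactants: 15 21-membered cyclic benzyl alkyl sulfone
Product: 18 (E)-13,14-didehydro tri-O-methyl macrocycle (20-membered ring; C13=C14 conjugated to ring A), via α-bromo sulfone 16 (not isolated), via episulfone 17 (not isolated)
Conditions: CBr2F2, KOH/Al2O3, t-BuOH/CH2Cl2, 5 °C → rt
Reagents that add atoms: none
Why: Ramberg–Bäcklund reaction with in situ halogenation, a method established for benzylic sulfones and cyclophane-type rings. KOH on alumina removes a proton at C14 of 15, the most acidic site because it lies between the sulfonyl group and ring A, and the carbanion abstracts bromine from CBr2F2 to give 16; the bromodifluoromethyl anion left over is protonated or breaks down to bromide and difluorocarbene, which the base consumes. Deprotonation at C13 then displaces bromide from C14 in a 3-exo-tet closure to the episulfone 17, which loses its SO2 unit by cheletropic extrusion and leaves the C13=C14 double bond. The 20-membered ring therefore arises by contraction of the 21-membered ring and not by an end-to-end closure, so the step is unimolecular and needs no dilution. Which α-carbon is brominated does not matter for the constitution, because both α-bromo sulfones lead to the same episulfone; what the step needs is a single halogenation, and the fast closure of 16 together with a bromine donor that reacts only with carbanions (so the methoxy arenes are not brominated) should secure it. No stereocentre is created; 17 is expected to equilibrate to the trans isomer under base and give mainly the E alkene, but either geometry is acceptable since step 11 removes it.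

Step 11
Reactants: 18 (E)-13,14-didehydro tri-O-methyl macrocycle
Product: 19 tri-O-methyl ether of the target (saturated 20-membered macrocycle)
Conditions: H2 (1 atm), Pd/C, EtOAc, rt
Reagents that add atoms: none
Why: Catalytic hydrogenation of a conjugated disubstituted alkene; either alkene isomer gives 19, and aryl ethers are untouched.

Step 12
Reactants: 19 tri-O-methyl ether of the target
Product: 20 target CNP0173380.0 (20-membered macrocyclic diaryl ether triphenol)
Conditions: BBr3 (excess), CH2Cl2, −78 °C → rt; then H2O
Reagents that add atoms: none
Why: Lewis acid cleavage of aryl methyl ethers (boron binds oxygen, bromide attacks the methyl carbon by SN2); the diaryl ether offers no carbon open to SN2 and should survive, and hydrolysis of the aryl borates on work-up releases the three phenols.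

## Compound list

1 | 3,5-dimethoxybenzaldehyde | COc1cc(C=O)cc(OC)c1 | starting material
2 | 2-bromo-3,5-dimethoxybenzaldehyde | COc1cc(OC)c(Br)c(C=O)c1 | intermediate
3 | methyl 3-hydroxy-5-methoxybenzoate | COC(=O)c1cc(O)cc(OC)c1 | starting material
4 | methyl 3-(2-formyl-4,6-dimethoxyphenoxy)-5-methoxybenzoate | COC(=O)c1cc(OC)cc(Oc2c(C=O)cc(OC)cc2OC)c1 | intermediate
5 | 12-bromododecan-1-ol | OCCCCCCCCCCCCBr | starting material
6 | (12-hydroxydodecyl)triphenylphosphonium bromide | [Br-].OCCCCCCCCCCCC[P+](c1ccccc1)(c1ccccc1)c1ccccc1 | intermediate
7 | sodium 12-(triphenylphosphoranylidene)dodecan-1-olate (ylide alkoxide, not isolated) | [Na+].[O-]CCCCCCCCCCCC=P(c1ccccc1)(c1ccccc1)c1ccccc1 | intermediate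
8 | methyl 3-[2-[(1Z)-13-hydroxytridec-1-en-1-yl]-4,6-dimethoxyphenoxy]-5-methoxybenzoate (Z drawn; any E isomer is carried along) | COC(=O)c1cc(OC)cc(Oc2c(/C=C\CCCCCCCCCCCO)cc(OC)cc2OC)c1 | intermediate
9 | methyl 3-[2-(13-hydroxytridecyl)-4,6-dimethoxyphenoxy]-5-methoxybenzoate | COC(=O)c1cc(OC)cc(Oc2c(CCCCCCCCCCCCCO)cc(OC)cc2OC)c1 | intermediate
10 | 13-[2-[3-(hydroxymethyl)-5-methoxyphenoxy]-3,5-dimethoxyphenyl]tridecan-1-ol | COc1cc(CO)cc(Oc2c(CCCCCCCCCCCCCO)cc(OC)cc2OC)c1 | intermediate
11 | 1-(13-bromotridecyl)-2-[3-(bromomethyl)-5-methoxyphenoxy]-3,5-dimethoxybenzene | COc1cc(CBr)cc(Oc2c(CCCCCCCCCCCCCBr)cc(OC)cc2OC)c1 | intermediate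
12 | sodium [3-[2-(13-bromotridecyl)-4,6-dimethoxyphenoxy]-5-methoxyphenyl]methanethiolate (not isolated) | [Na+].COc1cc(C[S-])cc(Oc2c(CCCCCCCCCCCCCBr)cc(OC)cc2OC)c1 | intermediate
13 | 21-membered cyclic sulfide: the ring A benzylic CH2 and C13 of the ring B chain joined through S; three OMe groups | COc1cc2cc(c1)Oc1c(OC)cc(OC)cc1CCCCCCCCCCCCCSC2 | intermediate
14 | sulfoxide of 13 (racemic at sulfur, not isolated) | COc1cc2cc(c1)Oc1c(OC)cc(OC)cc1CCCCCCCCCCCCCS(=O)C2 | intermediate
15 | 21-membered cyclic benzyl alkyl sulfone (S,S-dioxide of 13) | COc1cc2cc(c1)Oc1c(OC)cc(OC)cc1CCCCCCCCCCCCCS(=O)(=O)C2 | intermediate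
16 | α-bromo sulfone: 15 with Br on the benzylic carbon C14 (racemic, not isolated) | COc1cc2cc(c1)Oc1c(OC)cc(OC)cc1CCCCCCCCCCCCCS(=O)(=O)C2Br | intermediate
17 | episulfone: thiirane 1,1-dioxide spanning C13 and C14, trans, racemic (one enantiomer drawn, not isolated) | COc1cc2cc(c1)Oc1c(OC)cc(OC)cc1CCCCCCCCCCCC[C@@H]1[C@@H]2S1(=O)=O | intermediate
18 | tri-O-methyl 20-membered macrocycle with an (E) C13=C14 double bond conjugated to ring A | COc1cc2cc(c1)Oc1c(OC)cc(OC)cc1CCCCCCCCCCCC/C=C/2 | intermediate
19 | tri-O-methyl ether of the target (saturated 20-membered macrocycle) | COc1cc2cc(c1)Oc1c(OC)cc(OC)cc1CCCCCCCCCCCCCC2 | intermediate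
20 | CNP0173380.0: 20-membered macrocycle, (CH2)14 chain and ether oxygen bridging a 5-hydroxy-1,3-phenylene ring A and a 2,4-dihydroxyphenoxy-type ring B | Oc1cc2cc(c1)Oc1c(O)cc(O)cc1CCCCCCCCCCCCCC2 | target

## Step count and risks

Total step count: 12. Longest linear sequence: 11 steps (1 to 20 through steps 1, 2 and 4–12; step 3 prepares the phosphonium salt on a side branch).

**Step 10 (key step).**
- What may go wrong: a second bromination of the benzylic carbon of 16 before C13 is deprotonated, since the remaining benzylic proton of 16 is more acidic than the C13 protons; this would lead to a bromoalkene after contraction. The reaction may also be incomplete if the lipophilic macrocycle adsorbs poorly on the solid base.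
- Fallback: halogenate once, before the sulfone is made, and isolate the halo sulfone. Setting out from sulfide 13, one equivalent of NCS in CH2Cl2 at 0 °C should chlorinate the benzylic carbon through the chlorosulfonium and thionium ions to give the α-chloro sulfide F1. Oxidation with mCPBA then gives the α-chloro sulfone F2, and KOt-Bu in THF at 0 °C brings about the contraction with no halogen donor present. The route is rejoined at 18.

**Step 8.**
- What may go wrong: intermolecular S-alkylation leading to oligomers instead of end-to-end closure, and solvolysis of the benzylic bromide in hot ethanol before sulfide reaches it.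
- Fallback: make the two C–S bonds one at a time. Setting out from 11, one equivalent of potassium thioacetate in acetone at 0 °C should react selectively at the benzylic bromide and give the S-benzyl thioacetate F3. Slow addition of F3 to Cs2CO3 in MeOH/DMF at 50 °C then liberates the cesium thiolate by methanolysis, and this closes on the remaining primary bromide intramolecularly. The route is rejoined at 13.

**Step 2.**
- What may go wrong: slow oxidative addition at the di-ortho-substituted, electron-rich C–Br bond, so that hydrodebromination of 2 and base-induced decay of the aldehyde overtake the coupling.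
- Fallback: reverse the roles of the rings, so that the hindered ring becomes the phenol and the unhindered ring the halide. Setting out from 2, ethylene glycol and TsOH in refluxing toluene give the dioxolane F4. Bromine–lithium exchange with n-BuLi at −78 °C, quench with B(OMe)3 and oxidative work-up with H2O2/NaOH give 2-(1,3-dioxolan-2-yl)-4,6-dimethoxyphenol F5. Coupling of F5 with purchased methyl 3-bromo-5-methoxybenzoate F6 (CuI, picolinic acid, K3PO4, DMSO, 90 °C) gives the diaryl ether acetal F7, and aqueous HCl in THF unmasks the aldehyde. The route is rejoined at 4.

**Step 4.**
- What may go wrong: attack of the ylide alkoxide on the methyl ester (acylation or ester exchange), and incomplete ylide formation from the sparingly soluble hydroxy salt.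
- Fallback: remove the alkoxide from the reagent. Setting out from 5, TBSCl and imidazole give the silyl ether F8 and PPh3 gives the phosphonium salt F9. One equivalent of NaN(SiMe3)2 followed by aldehyde 4 gives the silylated alkene F10, and Bu4NF in THF frees the alcohol. The route is rejoined at 8.

## Further compounds

F1 | step 10 | α-chloro sulfide: 13 with Cl on the benzylic carbon (racemic) | COc1cc2cc(c1)Oc1c(OC)cc(OC)cc1CCCCCCCCCCCCCSC2Cl
F2 | step 10 | α-chloro sulfone: 15 with Cl on the benzylic carbon (racemic) | COc1cc2cc(c1)Oc1c(OC)cc(OC)cc1CCCCCCCCCCCCCS(=O)(=O)C2Cl
F3 | step 8 | S-[[3-[2-(13-bromotridecyl)-4,6-dimethoxyphenoxy]-5-methoxyphenyl]methyl] ethanethioate | COc1cc(CSC(C)=O)cc(Oc2c(CCCCCCCCCCCCCBr)cc(OC)cc2OC)c1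
F4 | step 2 | 2-(2-bromo-3,5-dimethoxyphenyl)-1,3-dioxolane | COc1cc(OC)c(Br)c(c1)C1OCCO1
F5 | step 2 | 2-(1,3-dioxolan-2-yl)-4,6-dimethoxyphenol | COc1cc(OC)c(O)c(c1)C1OCCO1
F6 | step 2 | methyl 3-bromo-5-methoxybenzoate (purchased coupling partner) | COC(=O)c1cc(Br)cc(OC)c1
F7 | step 2 | methyl 3-[2-(1,3-dioxolan-2-yl)-4,6-dimethoxyphenoxy]-5-methoxybenzoate | COC(=O)c1cc(OC)cc(Oc2c(C3OCCO3)cc(OC)cc2OC)c1
F8 | step 4 | (12-bromododecyloxy)(tert-butyl)dimethylsilane | CC(C)(C)[Si](C)(C)OCCCCCCCCCCCCBr
F9 | step 4 | [12-(tert-butyldimethylsilyloxy)dodecyl]triphenylphosphonium bromide | [Br-].CC(C)(C)[Si](C)(C)OCCCCCCCCCCCC[P+](c1ccccc1)(c1ccccc1)c1ccccc1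
F10 | step 4 | tert-butyldimethylsilyl ether of 8 (Z drawn) | COC(=O)c1cc(OC)cc(Oc2c(/C=C\CCCCCCCCCCCO[Si](C)(C)C(C)(C)C)cc(OC)cc2OC)c1
A1 | alternative 1 | macrocycle with ring B as monoacetate (free OH next to the ether carbon, acetate para to it) and ring A as methyl ether | COc1cc2cc(c1)Oc1c(O)cc(OC(C)=O)cc1CCCCCCCCCCCCCC2
A2 | alternative 1 | macrocyclic 3-acetoxy-1,4-enyne: (E) enol ether of ring A whose internal alkene carbon carries the 14-carbon chain and a racemic 1-acetoxyprop-2-yn-1-yl group | COc1cc2cc(c1)O/C=C(/C(OC(C)=O)C#C)CCCCCCCCCCCCCC2
A3 | alternative 2 | tri-O-methyl macrocycle with chain carbon 1 as a 1,3-dithiane | COc1cc2cc(c1)Oc1c(OC)cc(OC)cc1C1(SCCCS1)CCCCCCCCCCCCC2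
A4 | alternative 2 | 2-[2-[3-(13-bromotridecyl)-5-methoxyphenoxy]-3,5-dimethoxyphenyl]-1,3-dithiane | COc1cc(CCCCCCCCCCCCCBr)cc(Oc2c(C3SCCCS3)cc(OC)cc2OC)c1
A5 | alternative 3 | tri-O-methyl macrocycle with a methyl ester on the ring A carbon between C-OMe and C-OAr | COC(=O)c1c(OC)cc2cc1Oc1c(OC)cc(OC)cc1CCCCCCCCCCCCCC2
A6 | alternative 3 | methyl 6-[14-[2-(ethynyloxy)-3,5-dimethoxyphenyl]tetradecyl]-4-methoxy-2-oxo-2H-pyran-3-carboxylate | C#COc1c(OC)cc(OC)cc1CCCCCCCCCCCCCCc1cc(OC)c(C(=O)OC)c(=O)o1
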